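The rate constants are those of an exercise; the result is computed.

The reading is taken at a fixed conversion, not at a fixed clock time, so its moment shifts with whatever charge is varied.

left-handed substrate 0.20 mM; coupling partner 0.600 equiv; free catalyst 2 mol%; right-handed substrate 0.20 mM

    coupling partner ⇌ dormant form (K1 = 0.61, k1 = 0.15 s⁻¹)
    coupling partner + catalyst intermediate A → free catalyst + left-handed product (k2 = 54000 L mol⁻¹ s⁻¹)
    coupling partner + catalyst intermediate B → free catalyst + right-handed product (k3 = 610 L mol⁻¹ s⁻¹)
    free catalyst + right-handed substrate ⇌ catalyst intermediate B (K4 = 2000 L mol⁻¹, k4 = 6.0 × 10⁵ L mol⁻¹ s⁻¹)
    free catalyst + left-handed substrate ⇌ catalyst intermediate A (K5 = 1.3 × 10⁵ L mol⁻¹, k5 = 4.6 × 10⁵ L mol⁻¹ s⁻¹)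

- apparent order in coupling partner when 10% of the left-handed substrate and right-handed substrate together are converted (percent change of the rate of making left-handed product for one percent more coupling partner charged)
- apparent order in free catalyst when 10% of the left-handed substrate and right-handed substrate together are converted (percent change of the rate of making left-handed product for one percent more free catalyst charged)

- free catalyst is single-handed; left-handed substrate and right-handed substrate are mirror images of each other, charged as a racemate, each of them at the stated concentration
- what is bound to the catalyst counts as converted
- charge of left-handed substrate (flask): 0.20 mM

Start this flask with step 2 as the main step and catalyst intermediate A as the resting state. Binding of the left-handed substrate weighs 26.0 against 0.40 for the right-handed substrate, and capture at 92.0 s⁻¹ is faster than turnover at 6.5 s⁻¹. With partner and catalyst as the two variables, the rate is then first order in each, so both orders start at 1.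

Now count turnovers. The reading needs 10.0 catalyst loads of conversion, and the bound load counts as converted, which leaves 9.00 turnovers. The coupling partner charged pays for 30.0. This fixed withdrawal makes one percent more partner a larger percentage of the remainder, so the order in partner rises to 1.43. The order in catalyst rises to 1.05, since more catalyst holds more substrate bound and fewer turnovers are needed.

Then add the dormant form. Those turnovers take 1.39 s at the charged rate, shorter than the 1.75 s relaxation half-life, so the dormant pool is reckoned as still filling at the reading. Turnover and loss to the dormant form are both first order in free partner, so their ratio does not depend on how much partner is present. With the catalyst charged taken as catalyst intermediate A, that ratio, k1 over k2 times the catalyst charged, is the dormant toll, the partner gone dormant per turnover: 0.694. The reading therefore costs 15.2 turnovers' worth of free partner. This gives my reckoning of 2.03 in partner. In catalyst it gives 1.54, since more catalyst also lowers the toll. Both numbers leave out the return from the dormant form, so I hold them as high.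

The forecast, which differs from this reckoning, gave 1.7 (1.1 to 2) and 1.2 (1 to 1.4), holding that “extra partner charged raises the free partner more than proportionally”.

The flask gives 1.7 in coupling partner and 1.3 in free catalyst, both lower than the reckoning. The conversion is reached at 2.24 s, with left-handed product forming at 0.0118 mM s⁻¹. The dormant toll counted in the flask, as dormant form per left-handed product, is 0.663 at 1.50 s, against 0.694 reckoned, and 0.283 at 7.50 s.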